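**Retrosynthetic overview**

1. Locants in the text are eudesmane locants: ring B = C5–C10 (methyl on C10), side chain C1–C4 (methyl on C4), lactone carbons C11–C13 closed on O8; compound names keep their own systematic locants.
2. Last: both isobutyrates (O1, O6) by acylation of diol 19; before that the α-methylene lactone ring by oxidative lactonisation of a 2-methylene-1,4-diol (C12 onto O8). Ring order: ring B first (taken from an arene), lactone last.
3. Key disconnection C4–C5: enol triflate 10 of ring B plus achiral (Z)-pent-3-en-1-ol in an enantioselective redox-relay Heck reaction, which brings in all five side-chain carbons, sets C4 and leaves C1 as the aldehyde.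
4. Enabling feature: C5=C10 is the tetrasubstituted enol of a 2-methylcyclohexanone (C5 = carbonyl carbon), and C4 is an H-bearing stereocentre joined to the oxygenated terminus C1 by the saturated C3–C2 bridge, so the C1–O function is the sink of palladium chain walking from a C3=C4 alkene.
5. Ring B: 4-methoxy-2-methylphenol → quinone monoketal (O at C5 and C8, methyl on C10); C7 by rhodium-catalysed asymmetric alkenylation, C6–O by enolate oxidation anti to C7, C5–OTf by conjugate reduction/triflation, C8–OH by hydride attack anti to C7.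

Key step: step 7

Assumption: the sense of induction in step 3 is taken from the usual model ((R)-BINAP by analogy with cyclohex-2-enone); if this sense proves opposite, the enantiomeric ligand is used and nothing else changes. In step 7 the enantiomer of the pyridine–oxazoline ligand is chosen to deliver 12 from the (Z)-alkenol.

**Route**

Step 1
Reactants: 1 4-methoxy-2-methylphenol
Product: 2 4,4-dimethoxy-2-methylcyclohexa-2,5-dien-1-one
Conditions: PhI(OAc)2 (1.1 equiv), MeOH, 0 °C
Reagents that add atoms: methanol (CO)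
Why: Oxidative dearomatization of a para-methoxyphenol, in which methanol captures the oxidised ring at the methoxy-bearing carbon to give the quinone monoketal that already holds oxygen at C5 and C8 and the methyl on C10; no stereocentre is formed.

Step 2
Reactants: 3 tert-butyldimethyl(prop-2-yn-1-yloxy)silane
Product: 4 tert-butyldimethyl{[2-(4,4,5,5-tetramethyl-1,3,2-dioxaborolan-2-yl)prop-2-en-1-yl]oxy}silane
Conditions: B2pin2 (1.1 equiv), CuCl (5 mol %), 1,3-dimesitylimidazolinium chloride (5 mol %), NaOt-Bu (20 mol %), MeOH (2 equiv), THF, −50 → −15 °C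
Reagents that add atoms: bis(pinacolato)diboron (CC1(C)OB(OC1(C)C)B1OC(C)(C)C(C)(C)O1)
Why: Copper-catalysed protoboration of a terminal alkyne (boryl-copper addition, then protonation by methanol), in which the N-aryl carbene ligand and the propargylic oxygen place boron on the internal carbon; no stereocentre is formed.

Step 3
Reactants: 2 4,4-dimethoxy-2-methylcyclohexa-2,5-dien-1-one; 4 tert-butyldimethyl{[2-(4,4,5,5-tetramethyl-1,3,2-dioxaborolan-2-yl)prop-2-en-1-yl]oxy}silane
Product: 5 (5R)-5-[3-(TBSO)prop-1-en-2-yl]-4,4-dimethoxy-2-methylcyclohex-2-en-1-one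
Conditions: [RhCl(cod)]2 (2.5 mol %), (R)-BINAP (6 mol %), Et3N (1 equiv), dioxane/H2O 10:1, 40 °C
Reagents that add atoms: none
Why: Rhodium-catalysed asymmetric 1,4-addition of an alkenylboron reagent to an enone (Hayashi–Miyaura reaction), in which the alkenylrhodium adds to the unsubstituted enone (the methyl-bearing enone is far less reactive) and the BINAP ligand selects the enone face, which sets C7.

Step 4
Reactants: 5 (5R)-5-[3-(TBSO)prop-1-en-2-yl]-4,4-dimethoxy-2-methylcyclohex-2-en-1-one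
Product: 7 (5S,6S)-5-[3-(TBSO)prop-1-en-2-yl]-6-hydroxy-4,4-dimethoxy-2-methylcyclohex-2-en-1-one, via sodium dienolate 6 (not isolated)
Conditions: NaN(SiMe3)2 (1.1 equiv), THF, −78 °C; then 2-(phenylsulfonyl)-3-phenyloxaziridine (1.3 equiv), −78 °C; aq. NH4Cl
Reagents that add atoms: 2-(phenylsulfonyl)-3-phenyloxaziridine (O=S(=O)(N1OC1c1ccccc1)c1ccccc1)
Why: Kinetic deprotonation at the only α-CH2 gives the cross-conjugated enolate, and oxygen transfer from the N-sulfonyloxaziridine (Davis oxidation) occurs on the face opposite to the neighbouring alkenyl group, which sets C6–O trans to C7.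

Step 5
Reactants: 7 (5S,6S)-5-[3-(TBSO)prop-1-en-2-yl]-6-hydroxy-4,4-dimethoxy-2-methylcyclohex-2-en-1-one
Product: 8 (5S,6S)-6-(TBSO)-5-[3-(TBSO)prop-1-en-2-yl]-4,4-dimethoxy-2-methylcyclohex-2-en-1-one
Conditions: TBSCl (1.5 equiv), imidazole (3 equiv), DMF, 23 → 40 °C
Reagents that add atoms: tert-butyldimethylsilyl chloride (CC(C)(C)[Si](C)(C)Cl)
Why: Standard silylation of a secondary alcohol with a silyl chloride and imidazole, chosen over a silyl triflate so that the dimethyl ketal is not activated; no stereocentre is touched.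

Step 6
Reactants: 8 (5S,6S)-6-(TBSO)-5-[3-(TBSO)prop-1-en-2-yl]-4,4-dimethoxy-2-methylcyclohex-2-en-1-one
Product: 10 (5S,6S)-6-(TBSO)-5-[3-(TBSO)prop-1-en-2-yl]-4,4-dimethoxy-2-methylcyclohex-1-en-1-yl trifluoromethanesulfonate, via lithium enolate 9 (not isolated)
Conditions: LiBH(s-Bu)3 (1.05 equiv), THF, −78 °C; then PhNTf2 (1.2 equiv), −78 → 0 °C; aq. NH4Cl
Reagents that add atoms: N-phenylbis(trifluoromethanesulfonimide) (O=S(=O)(N(c1ccccc1)S(=O)(=O)C(F)(F)F)C(F)(F)F)
Why: Conjugate reduction of the β-unsubstituted α-methyl enone by the bulky trialkylborohydride gives the enolate with the double bond fixed between C5 and C10, and O-sulfonylation turns it into the tetrasubstituted enol triflate without forming a new stereocentre.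

Step 7
Reactants: 10 (5S,6S)-6-(TBSO)-5-[3-(TBSO)prop-1-en-2-yl]-4,4-dimethoxy-2-methylcyclohex-1-en-1-yl trifluoromethanesulfonate; 11 (Z)-pent-3-en-1-ol
Product: 12 (4S)-4-{(5S,6S)-6-(TBSO)-5-[3-(TBSO)prop-1-en-2-yl]-4,4-dimethoxy-2-methylcyclohex-1-en-1-yl}pentanal
Conditions: Pd2(dba)3 (5 mol %), 4-tert-butyl-2-[5-(trifluoromethyl)pyridin-2-yl]-4,5-dihydrooxazole (12 mol %) as the single enantiomer that gives the (4S)-aldehyde, 11 (3 equiv), 2,6-di-tert-butylpyridine (1.5 equiv), 3 Å molecular sieves, DMA, 23 °C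
Reagents that add atoms: none
Why: Zerovalent palladium inserts into the C5–OTf bond of 10 to give a cationic alkenylpalladium, which adds syn across the (Z)-alkene of 11 with C5 on C4 (the alkene carbon remote from the hydroxyl) and palladium on C3; repeated β-hydride elimination and reinsertion then walk palladium along C3–C2 to C1, where loss of the carbinol hydrogen releases aldehyde 12 and HPdOTf, which the pyridine base takes up. The closest known reaction type is the enantioselective redox-relay Heck alkenylation of acyclic homoallylic alkenols with alkenyl triflates, which gives γ-alkenyl aldehydes. No ring is closed. The new stereocentre C4 is set in the migratory insertion by the chiral pyridine–oxazoline ligand, which selects the alkene face, with the Z geometry of 11 fixing the sense and the ring stereocentres C6 and C7 expected to be overridden by the catalyst. The step needs insertion at C4 and not C3, which the polarisation of the alkene by the homoallylic hydroxyl should secure, and relay toward C1 and not β-hydride loss from C4, which is disfavoured because the resulting diene would be twisted against the tetrasubstituted ring alkene while the alcohol is the thermodynamic sink. The 1,1-disubstituted alkene on C7 cannot reach the alkenylpalladium in a favourable ring size, and the ketal and silyl ethers are protected from triflic acid by the hindered base.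

Step 8
Reactants: 12 (4S)-4-{(5S,6S)-6-(TBSO)-5-[3-(TBSO)prop-1-en-2-yl]-4,4-dimethoxy-2-methylcyclohex-1-en-1-yl}pentanal
Product: 13 (4S)-4-{(5S,6S)-6-(TBSO)-5-[3-(TBSO)prop-1-en-2-yl]-2-methyl-4-oxocyclohex-1-en-1-yl}pentanal
Conditions: PPTS (0.2 equiv), acetone/H2O 10:1, 23 °C; used directly
Reagents that add atoms: water (O)
Why: Mild acid-catalysed ketal hydrolysis frees the C8 ketone while both silyl ethers stay and the alkene stays out of conjugation; because this β-siloxy ketone could eliminate and aromatize, it is reduced at once; no stereocentre is formed.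

Step 9
Reactants: 13 (4S)-4-{(5S,6S)-6-(TBSO)-5-[3-(TBSO)prop-1-en-2-yl]-2-methyl-4-oxocyclohex-1-en-1-yl}pentanal
Product: 14 (1R,5S,6R)-5-(TBSO)-6-[3-(TBSO)prop-1-en-2-yl]-4-[(2S)-5-hydroxypentan-2-yl]-3-methylcyclohex-3-en-1-ol
Conditions: LiBH(s-Bu)3 (2.5 equiv), THF, −78 °C; aq. NH4Cl
Reagents that add atoms: none
Why: Hydride reduction with a bulky trialkylborohydride reduces the aldehyde to the C1 alcohol and attacks the C8 ketone from the face opposite to the C7 substituent (equatorial attack), which gives the axial C8 alcohol cis to C7–C11 as needed for the cis-fused lactone.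

Step 10
Reactants: 14 (1R,5S,6R)-5-(TBSO)-6-[3-(TBSO)prop-1-en-2-yl]-4-[(2S)-5-hydroxypentan-2-yl]-3-methylcyclohex-3-en-1-ol
Product: 15 (1R,5S,6R)-5-(TBSO)-6-(3-hydroxyprop-1-en-2-yl)-4-[(2S)-5-hydroxypentan-2-yl]-3-methylcyclohex-3-en-1-ol
Conditions: camphorsulfonic acid (0.1 equiv), MeOH/CH2Cl2 1:1, 0 °C
Reagents that add atoms: none
Why: Acid-catalysed methanolysis of silyl ethers, in which the unhindered primary allylic silyl ether is cleaved much faster than the secondary one at C6 that is shielded by the tetrasubstituted alkene and by C7.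

Step 11
Reactants: 15 (1R,5S,6R)-5-(TBSO)-6-(3-hydroxyprop-1-en-2-yl)-4-[(2S)-5-hydroxypentan-2-yl]-3-methylcyclohex-3-en-1-ol
Product: 18 (3aR,4S,7aR)-4-(TBSO)-5-[(2S)-5-hydroxypentan-2-yl]-6-methyl-3-methylidene-3a,4,7,7a-tetrahydro-1-benzofuran-2(3H)-one, via hydroxy enal 16 (not isolated), via lactol 17 (not isolated)
Conditions: activated MnO2 (25 equiv), CH2Cl2, 23 °C
Reagents that add atoms: none
Why: Oxidative lactonisation of a 2-methylene-1,4-diol: MnO2 oxidises only the allylic primary alcohol to the enal, the cis C8 hydroxyl adds to it (5-exo-trig) to give the lactol, and MnO2 oxidises this lactol to the α-methylene lactone, the ring fusion being cis because C7 and C8 were set in steps 3 and 9 and the saturated C1 alcohol being untouched.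

Step 12
Reactants: 18 (3aR,4S,7aR)-4-(TBSO)-5-[(2S)-5-hydroxypentan-2-yl]-6-methyl-3-methylidene-3a,4,7,7a-tetrahydro-1-benzofuran-2(3H)-one
Product: 19 (3aS,4S,7aR)-4-hydroxy-5-[(2S)-5-hydroxypentan-2-yl]-6-methyl-3-methylidene-3a,4,7,7a-tetrahydro-1-benzofuran-2(3H)-one
Conditions: HF·pyridine, pyridine/THF, 0 → 23 °C
Reagents that add atoms: none
Why: Fluoride-mediated desilylation with buffered HF·pyridine, which avoids basic fluoride sources that would add to the α-methylene lactone; no stereocentre is touched (the descriptor at C3a changes only through priorities).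

Step 13
Reactants: 19 (3aS,4S,7aR)-4-hydroxy-5-[(2S)-5-hydroxypentan-2-yl]-6-methyl-3-methylidene-3a,4,7,7a-tetrahydro-1-benzofuran-2(3H)-one
Product: 20 (3aR,4S,7aR)-6-methyl-3-methylidene-5-[(2S)-5-(2-methylpropanoyloxy)pentan-2-yl]-2-oxo-2,3,3a,4,7,7a-hexahydro-1-benzofuran-4-yl 2-methylpropanoate
Conditions: (i-PrCO)2O (3 equiv), Et3N (4 equiv), DMAP (0.1 equiv), CH2Cl2, 0 → 23 °C
Reagents that add atoms: isobutyric anhydride (CC(C)C(=O)OC(=O)C(C)C)
Why: Nucleophile-catalysed acylation (DMAP acyl transfer) esterifies the primary C1 and the secondary allylic C6 hydroxyl in one operation to give the target; no stereocentre is touched.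

**Compound list** (TBS = tert-butyldimethylsilyl)

1 | 4-methoxy-2-methylphenol | COc1ccc(O)c(C)c1 | starting material
2 | 4,4-dimethoxy-2-methylcyclohexa-2,5-dien-1-one | COC1(OC)C=CC(=O)C(C)=C1 | intermediate
3 | tert-butyldimethyl(prop-2-yn-1-yloxy)silane | C#CCO[Si](C)(C)C(C)(C)C | starting material
4 | tert-butyldimethyl{[2-(4,4,5,5-tetramethyl-1,3,2-dioxaborolan-2-yl)prop-2-en-1-yl]oxy}silane | C=C(CO[Si](C)(C)C(C)(C)C)B1OC(C)(C)C(C)(C)O1 | intermediate
5 | (5R)-5-{3-[(tert-butyldimethylsilyl)oxy]prop-1-en-2-yl}-4,4-dimethoxy-2-methylcyclohex-2-en-1-one | COC1(OC)C=C(C)C(=O)C[C@@H]1C(=C)CO[Si](C)(C)C(C)(C)C | intermediate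
6 | sodium dienolate of 5 (sodium oxide on ring C1, double bond C1=C6) | COC1(OC)C=C(C)C(O[Na])=C[C@@H]1C(=C)CO[Si](C)(C)C(C)(C)C | intermediate
7 | (5S,6S)-5-{3-[(tert-butyldimethylsilyl)oxy]prop-1-en-2-yl}-6-hydroxy-4,4-dimethoxy-2-methylcyclohex-2-en-1-one | COC1(OC)C=C(C)C(=O)[C@@H](O)[C@@H]1C(=C)CO[Si](C)(C)C(C)(C)C | intermediate
8 | (5S,6S)-6-[(tert-butyldimethylsilyl)oxy]-5-{3-[(tert-butyldimethylsilyl)oxy]prop-1-en-2-yl}-4,4-dimethoxy-2-methylcyclohex-2-en-1-one | COC1(OC)C=C(C)C(=O)[C@@H](O[Si](C)(C)C(C)(C)C)[C@@H]1C(=C)CO[Si](C)(C)C(C)(C)C | intermediate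
9 | lithium (5S,6S)-6-[(tert-butyldimethylsilyl)oxy]-5-{3-[(tert-butyldimethylsilyl)oxy]prop-1-en-2-yl}-4,4-dimethoxy-2-methylcyclohex-1-en-1-olate | COC1(OC)CC(C)=C(O[Li])[C@@H](O[Si](C)(C)C(C)(C)C)[C@@H]1C(=C)CO[Si](C)(C)C(C)(C)C | intermediate
10 | (5S,6S)-6-[(tert-butyldimethylsilyl)oxy]-5-{3-[(tert-butyldimethylsilyl)oxy]prop-1-en-2-yl}-4,4-dimethoxy-2-methylcyclohex-1-en-1-yl trifluoromethanesulfonate | COC1(OC)CC(C)=C(OS(=O)(=O)C(F)(F)F)[C@@H](O[Si](C)(C)C(C)(C)C)[C@@H]1C(=C)CO[Si](C)(C)C(C)(C)C | intermediate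
11 | (Z)-pent-3-en-1-ol | C/C=C\CCO | starting material
12 | (4S)-4-[(5S,6S)-6-[(tert-butyldimethylsilyl)oxy]-5-{3-[(tert-butyldimethylsilyl)oxy]prop-1-en-2-yl}-4,4-dimethoxy-2-methylcyclohex-1-en-1-yl]pentanal | COC1(OC)CC(C)=C([C@@H](C)CCC=O)[C@@H](O[Si](C)(C)C(C)(C)C)[C@@H]1C(=C)CO[Si](C)(C)C(C)(C)C | intermediate
13 | (4S)-4-[(5S,6S)-6-[(tert-butyldimethylsilyl)oxy]-5-{3-[(tert-butyldimethylsilyl)oxy]prop-1-en-2-yl}-2-methyl-4-oxocyclohex-1-en-1-yl]pentanal | O=C1CC(C)=C([C@@H](C)CCC=O)[C@@H](O[Si](C)(C)C(C)(C)C)[C@@H]1C(=C)CO[Si](C)(C)C(C)(C)C | intermediate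
14 | (1R,5S,6R)-5-[(tert-butyldimethylsilyl)oxy]-6-{3-[(tert-butyldimethylsilyl)oxy]prop-1-en-2-yl}-4-[(2S)-5-hydroxypentan-2-yl]-3-methylcyclohex-3-en-1-ol | O[C@@H]1CC(C)=C([C@@H](C)CCCO)[C@@H](O[Si](C)(C)C(C)(C)C)[C@@H]1C(=C)CO[Si](C)(C)C(C)(C)C | intermediate
15 | (1R,5S,6R)-5-[(tert-butyldimethylsilyl)oxy]-6-(3-hydroxyprop-1-en-2-yl)-4-[(2S)-5-hydroxypentan-2-yl]-3-methylcyclohex-3-en-1-ol | O[C@@H]1CC(C)=C([C@@H](C)CCCO)[C@@H](O[Si](C)(C)C(C)(C)C)[C@@H]1C(=C)CO | intermediate
16 | 2-{(1R,2S,6R)-2-[(tert-butyldimethylsilyl)oxy]-6-hydroxy-3-[(2S)-5-hydroxypentan-2-yl]-4-methylcyclohex-3-en-1-yl}prop-2-enal | O[C@@H]1CC(C)=C([C@@H](C)CCCO)[C@@H](O[Si](C)(C)C(C)(C)C)[C@@H]1C(=C)C=O | intermediate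
17 | (3aR,4S,7aR)-4-[(tert-butyldimethylsilyl)oxy]-5-[(2S)-5-hydroxypentan-2-yl]-6-methyl-3-methylidene-2,3,3a,4,7,7a-hexahydro-1-benzofuran-2-ol (both anomers) | C=C1C(O)O[C@@H]2CC(C)=C([C@@H](C)CCCO)[C@@H](O[Si](C)(C)C(C)(C)C)[C@H]12 | intermediate
18 | (3aR,4S,7aR)-4-[(tert-butyldimethylsilyl)oxy]-5-[(2S)-5-hydroxypentan-2-yl]-6-methyl-3-methylidene-3a,4,7,7a-tetrahydro-1-benzofuran-2(3H)-one | C=C1C(=O)O[C@@H]2CC(C)=C([C@@H](C)CCCO)[C@@H](O[Si](C)(C)C(C)(C)C)[C@H]12 | intermediate
19 | (3aS,4S,7aR)-4-hydroxy-5-[(2S)-5-hydroxypentan-2-yl]-6-methyl-3-methylidene-3a,4,7,7a-tetrahydro-1-benzofuran-2(3H)-one | C=C1C(=O)O[C@@H]2CC(C)=C([C@@H](C)CCCO)[C@@H](O)[C@H]12 | intermediate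
20 | (3aR,4S,7aR)-6-methyl-3-methylidene-5-[(2S)-5-(2-methylpropanoyloxy)pentan-2-yl]-2-oxo-2,3,3a,4,7,7a-hexahydro-1-benzofuran-4-yl 2-methylpropanoate | C=C1C(=O)O[C@@H]2CC(C)=C([C@@H](C)CCCOC(=O)C(C)C)[C@@H](OC(=O)C(C)C)[C@H]12 | target

**Step count and risks**

Total steps: 13. Longest linear sequence: 12 steps (steps 1 and 3–13, from 1 to 20).

Steps most likely to fail:

1. Step 7 (key step). What may go wrong: β-hydride elimination back toward ring B (a conjugated diene instead of chain walking), insertion at C3 instead of C4, slow insertion at the hindered tetrasubstituted triflate, or a mismatch between the ligand and the C6/C7 stereocentres that erodes the selectivity at C4. Fallback, setting out from 10 and coming back at 13: Miyaura borylation (PdCl2(dppf), B2pin2, KOPh, toluene, 60 °C) gives the alkenylboronate F1. Rhodium-catalysed asymmetric 1,4-addition of F1 to (E)-but-2-enal (Hayashi–Miyaura reaction; [RhCl(C2H4)2]2, chiral diene ligand, aqueous KOH, dioxane) gives the 3-alkenylbutanal F2, with C4 set by the ligand. Wittig methoxymethylenation (Ph3P=CHOMe from the phosphonium chloride and KN(SiMe3)2, THF) gives the enol ether F3. The acid of step 8 then cleaves the enol ether and the ketal together to give 13.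

2. Step 6. What may go wrong: 1,2-reduction of the ketone competing with hydride delivery to the β-carbon next to the ketal, or migration of the C6 silyl group to the enolate oxygen before triflation. Fallback, setting out from 8 and coming back at 10: conjugate hydrosilylation with catalytic [(Ph3P)CuH]6 and PhMe2SiH (toluene, 23 °C) gives the dimethylphenylsilyl enol ether F4 with the double bond fixed between C5 and C10. MeLi (THF, 0 °C) then releases the lithium enolate 9, which is triflated with PhNTf2 to give 10.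

3. Step 3. What may go wrong: loss of the siloxy group from the alkenylrhodium intermediate (β-oxygen elimination to an allene), protodeboronation of 4, or poor facial selectivity, which would lower the enantiopurity of the whole route. Fallback, setting out from 2 and coming back at 5: the same [RhCl(cod)]2/(R)-BINAP system with potassium isopropenyltrifluoroborate (Et3N, toluene/H2O) gives the isopropenyl ketone F5, so that oxygen at C12 is introduced after the C–C bond. Allylic oxidation of the isopropenyl methyl group (SeO2 cat., t-BuOOH, CH2Cl2) gives the allylic alcohol F6. Silylation (TBSCl, imidazole, DMF) gives 5.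

Further compounds
F1 | step 7 | 2-[(5S,6S)-6-[(tert-butyldimethylsilyl)oxy]-5-{3-[(tert-butyldimethylsilyl)oxy]prop-1-en-2-yl}-4,4-dimethoxy-2-methylcyclohex-1-en-1-yl]-4,4,5,5-tetramethyl-1,3,2-dioxaborolane | COC1(OC)CC(C)=C(B2OC(C)(C)C(C)(C)O2)[C@@H](O[Si](C)(C)C(C)(C)C)[C@@H]1C(=C)CO[Si](C)(C)C(C)(C)C
F2 | step 7 | (3S)-3-[(5S,6S)-6-[(tert-butyldimethylsilyl)oxy]-5-{3-[(tert-butyldimethylsilyl)oxy]prop-1-en-2-yl}-4,4-dimethoxy-2-methylcyclohex-1-en-1-yl]butanal | COC1(OC)CC(C)=C([C@@H](C)CC=O)[C@@H](O[Si](C)(C)C(C)(C)C)[C@@H]1C(=C)CO[Si](C)(C)C(C)(C)C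
F3 | step 7 | (4S)-1-methoxy-4-[(5S,6S)-6-[(tert-butyldimethylsilyl)oxy]-5-{3-[(tert-butyldimethylsilyl)oxy]prop-1-en-2-yl}-4,4-dimethoxy-2-methylcyclohex-1-en-1-yl]pent-1-ene (E/Z mixture) | COC1(OC)CC(C)=C([C@@H](C)CC=COC)[C@@H](O[Si](C)(C)C(C)(C)C)[C@@H]1C(=C)CO[Si](C)(C)C(C)(C)C
F4 | step 6 | {[(5S,6S)-6-[(tert-butyldimethylsilyl)oxy]-5-{3-[(tert-butyldimethylsilyl)oxy]prop-1-en-2-yl}-4,4-dimethoxy-2-methylcyclohex-1-en-1-yl]oxy}dimethyl(phenyl)silane | COC1(OC)CC(C)=C(O[Si](C)(C)c2ccccc2)[C@@H](O[Si](C)(C)C(C)(C)C)[C@@H]1C(=C)CO[Si](C)(C)C(C)(C)C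
F5 | step 3 | (5R)-4,4-dimethoxy-2-methyl-5-(prop-1-en-2-yl)cyclohex-2-en-1-one | COC1(OC)C=C(C)C(=O)C[C@@H]1C(C)=C
F6 | step 3 | (5R)-5-(3-hydroxyprop-1-en-2-yl)-4,4-dimethoxy-2-methylcyclohex-2-en-1-one | COC1(OC)C=C(C)C(=O)C[C@@H]1C(=C)CO
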